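**Retrosynthetic overview**

1. Locants are those of the target, (1R,4Z,8R,12S,13R)-4,15,15-trimethyl-14-oxabicyclo[11.2.1]hexadec-4-ene-8,12-dicarboxylic acid; the oxolane is the ring C13–O14–C15–C1–C16.
2. Enabling feature: O14 joins C13 (which carries C12 and its carboxyl) to the fully substituted C15 (two methyl groups), itself bonded to C1. The oxolane is therefore the Cloke–Wilson isomer of a gem-dimethylcyclopropane C1–C15–C16 with a C13 ketone inside a chelating β-keto imide: disconnect O14–C15, reconnect C15–C16.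
3. The cyclopropyl ketone macrocycle (a bicyclo[12.1.0]pentadecene) comes from closing C3–C4 by intramolecular B-alkyl Suzuki–Miyaura coupling, after Evans acylation has joined C12–C13 between a chain imide and a vinylcyclopropane acid made from (+)-trans-chrysanthemic acid.
4. The chain imide comes from mono-tert-butyl pimelate by Evans allylation (sets C8), hydroboration–oxidation and Z-selective iodo-olefination (fixes the C4=C5 geometry).
5. Ring order: cyclopropane (chiral pool), then the 14-membered carbocycle, then the oxolane by 3→5 ring expansion, then C13–H by ionic hydrogenation and hydrolysis. The expansion follows the coupling because the vinyl group of the open-chain compound would compete with C15 as the cation-stabilising donor.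

Key step: step 13

Remark: enantiopure (1R,3R)-trans-chrysanthemic acid (1) is taken as the purchased chiral-pool material; the other stereocentres are set by the two enantiomeric benzyloxazolidinones and, for C13, by the bridged ring.

**Route**

Step 1
Reactants: 1 (1R,3R)-trans-chrysanthemic acid
Product: 3 (1R,3R)-3-formyl-2,2-dimethylcyclopropane-1-carboxylic acid, via ozonide 2 (not isolated)
Conditions: O3, CH2Cl2, −78 °C; then PPh3, −78 °C to rt
Reagents that add atoms: ozone, O=[O+][O-]
Why: Ozonolysis with reductive work-up should cleave the only C=C bond, the electron-rich trisubstituted side-chain olefin, to the aldehyde, while the cyclopropane and its two stereocentres are not touched (no new stereocentre).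

Step 2
Reactants: 3 (1R,3R)-3-formyl-2,2-dimethylcyclopropane-1-carboxylic acid
Product: 4 (1R,3R)-3-ethenyl-2,2-dimethylcyclopropane-1-carboxylic acid
Conditions: Ph3PCH3Br (2.5 equiv), KN(SiMe3)2 (2.4 equiv), THF, 0 °C; 3 added at −78 °C, then 0 °C; aq. HCl work-up
Reagents that add atoms: methyltriphenylphosphonium bromide, C[P+](c1ccccc1)(c1ccccc1)c1ccccc1.[Br-]
Why: Wittig methylenation with excess non-stabilised ylide (one equivalent of base is consumed by the carboxylic acid) should turn the formyl group into the vinyl group that becomes C2 and C3, the cold conditions leaving the trans-cyclopropane stereocentres unchanged.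

Step 3
Reactants: 5 7-tert-butoxy-7-oxoheptanoic acid; 6 (4S)-4-benzyl-1,3-oxazolidin-2-one
Product: 8 tert-butyl 7-[(4S)-4-benzyl-2-oxo-1,3-oxazolidin-3-yl]-7-oxoheptanoate, via mixed anhydride 7 (not isolated)
Conditions: t-BuCOCl, Et3N, THF, −20 °C; then LiCl, 6, rt
Reagents that add atoms: none
Why: N-Acylation of the oxazolidinone through the mixed pivalic anhydride (LiCl/Et3N activation) is the standard entry to Evans imides and leaves the tert-butyl ester intact.

Step 4
Reactants: 8 tert-butyl 7-[(4S)-4-benzyl-2-oxo-1,3-oxazolidin-3-yl]-7-oxoheptanoate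
Product: 9 tert-butyl (6R)-6-{[(4S)-4-benzyl-2-oxo-1,3-oxazolidin-3-yl]carbonyl}non-8-enoate
Conditions: NaN(SiMe3)2 (1.05 equiv), THF, −78 °C; allyl iodide, −78 to −45 °C
Reagents that add atoms: allyl iodide, C=CCI
Why: Evans asymmetric alkylation: the chelated Z-sodium enolate is attacked by allyl iodide on the face opposite to the benzyl group, which should set the future C8 stereocentre as R, and the less acidic tert-butyl ester is not enolised by one equivalent of base.

Step 5
Reactants: 9 tert-butyl (6R)-6-{[(4S)-4-benzyl-2-oxo-1,3-oxazolidin-3-yl]carbonyl}non-8-enoate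
Product: 10 7-tert-butyl 1-methyl (2R)-2-(prop-2-en-1-yl)heptanedioate
Conditions: MeMgBr, MeOH, CH2Cl2, 0 °C
Reagents that add atoms: methanol, CO
Why: Transesterification with bromomagnesium methoxide attacks the exocyclic imide carbonyl, releases the auxiliary without epimerising the α-centre and spares the tert-butyl ester.

Step 6
Reactants: 10 7-tert-butyl 1-methyl (2R)-2-(prop-2-en-1-yl)heptanedioate
Product: 12 7-tert-butyl 1-methyl (2R)-2-(3-hydroxypropyl)heptanedioate, via alkylborane 11 (not isolated)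
Conditions: 9-BBN, THF, 0 °C to rt; then H2O2, aq. NaOAc, 0 °C to rt
Reagents that add atoms: hydrogen peroxide, OO
Why: Hydroboration–oxidation: 9-BBN adds anti-Markovnikov to the terminal olefin and buffered peroxide oxidation gives the primary alcohol without touching either ester.

Step 7
Reactants: 12 7-tert-butyl 1-methyl (2R)-2-(3-hydroxypropyl)heptanedioate
Product: 13 7-tert-butyl 1-methyl (2R)-2-(3-oxopropyl)heptanedioate
Conditions: Dess–Martin periodinane, CH2Cl2, 0 °C to rt
Reagents that add atoms: none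
Why: Dess–Martin oxidation should give the aldehyde under mild conditions that do not epimerise the remote α-ester stereocentre.

Step 8
Reactants: 13 7-tert-butyl 1-methyl (2R)-2-(3-oxopropyl)heptanedioate
Product: 14 7-tert-butyl 1-methyl (2R)-2-[(3Z)-4-iodopent-3-en-1-yl]heptanedioate
Conditions: Ph3PEtI, n-BuLi, THF, rt; I2, −78 °C; NaN(SiMe3)2, −78 to −20 °C; then 13, −78 °C
Reagents that add atoms: ethyltriphenylphosphonium iodide, CC[P+](c1ccccc1)(c1ccccc1)c1ccccc1.[I-]; iodine, II
Why: Stork–Zhao-type Wittig olefination with the α-iodo ylide made in the flask should give the (Z)-2-iodoalk-2-ene with iodine cis to the chain, the geometry that later becomes the Z-configured C4=C5 bond.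

Step 9
Reactants: 14 7-tert-butyl 1-methyl (2R)-2-[(3Z)-4-iodopent-3-en-1-yl]heptanedioate
Product: 15 (6R,9Z)-10-iodo-6-(methoxycarbonyl)undec-9-enoic acid
Conditions: CF3CO2H, CH2Cl2, 0 °C to rt
Reagents that add atoms: none
Why: Acidolysis of the tert-butyl ester (loss of 2-methylpropene) frees the acid for the second auxiliary, while the methyl ester and the iodoalkene should survive cold trifluoroacetic acid.

Step 10
Reactants: 15 (6R,9Z)-10-iodo-6-(methoxycarbonyl)undec-9-enoic acid; 16 (4R)-4-benzyl-1,3-oxazolidin-2-one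
Product: 18 methyl (2R)-7-[(4R)-4-benzyl-2-oxo-1,3-oxazolidin-3-yl]-2-[(3Z)-4-iodopent-3-en-1-yl]-7-oxoheptanoate, via mixed anhydride 17 (not isolated)
Conditions: t-BuCOCl, Et3N, THF, −20 °C; then LiCl, 16, rt
Reagents that add atoms: none
Why: Mixed-anhydride N-acylation as in step 3, now with the enantiomeric auxiliary required for the C12 stereocentre.

Step 11
Reactants: 18 methyl (2R)-7-[(4R)-4-benzyl-2-oxo-1,3-oxazolidin-3-yl]-2-[(3Z)-4-iodopent-3-en-1-yl]-7-oxoheptanoate; 4 (1R,3R)-3-ethenyl-2,2-dimethylcyclopropane-1-carboxylic acid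
Product: 20 methyl (2R,6S)-7-[(4R)-4-benzyl-2-oxo-1,3-oxazolidin-3-yl]-6-{[(1R,3R)-3-ethenyl-2,2-dimethylcyclopropyl]carbonyl}-2-[(3Z)-4-iodopent-3-en-1-yl]-7-oxoheptanoate, via acid chloride 19 (not isolated)
Conditions: 4, (COCl)2, DMF (cat.), CH2Cl2, 0 °C to rt, evaporation; 18, NaN(SiMe3)2 (1.05 equiv), THF, −78 °C; then 19, −78 °C
Reagents that add atoms: none
Why: Evans C-acylation: the Z-sodium enolate of the imide (the α-branched methyl ester is not deprotonated at −78 °C) attacks the acid chloride on the face opposite to benzyl, which should set C12 as S, and the β-keto imide formed is configurationally stable because enolisation towards C12 is blocked by allylic 1,3-strain.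

Step 12
Reactants: 20 methyl (2R,6S)-7-[(4R)-4-benzyl-2-oxo-1,3-oxazolidin-3-yl]-6-{[(1R,3R)-3-ethenyl-2,2-dimethylcyclopropyl]carbonyl}-2-[(3Z)-4-iodopent-3-en-1-yl]-7-oxoheptanoate
Product: 22 methyl (1R,3S,7R,10Z,14R)-3-{[(4R)-4-benzyl-2-oxo-1,3-oxazolidin-3-yl]carbonyl}-11,15,15-trimethyl-2-oxobicyclo[12.1.0]pentadec-10-ene-7-carboxylate, via alkylborane 21 (not isolated)
Conditions: 9-BBN (1.5 equiv), THF, 0 °C to rt; then slow addition to PdCl2(dppf) (dppf = 1,1'-bis(diphenylphosphino)ferrocene), AsPh3, Cs2CO3, DMF/THF/H2O, rt, final concentration 1 mM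
Reagents that add atoms: none
Why: Chemoselective hydroboration of the monosubstituted vinyl group by 9-BBN (the iodoalkene and the hindered ketone react far more slowly), followed by intramolecular B-alkyl Suzuki–Miyaura coupling under high dilution, should close the 14-membered ring at C3–C4 with retention of the Z geometry; no stereocentre is formed.

Step 13
Reactants: 22 methyl (1R,3S,7R,10Z,14R)-3-{[(4R)-4-benzyl-2-oxo-1,3-oxazolidin-3-yl]carbonyl}-11,15,15-trimethyl-2-oxobicyclo[12.1.0]pentadec-10-ene-7-carboxylate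
Product: 23 methyl (1R,4Z,8R,12S)-12-{[(4R)-4-benzyl-2-oxo-1,3-oxazolidin-3-yl]carbonyl}-4,15,15-trimethyl-14-oxabicyclo[11.2.1]hexadeca-4,13(16)-diene-8-carboxylate
Conditions: Sc(O3SCF3)3 (20 mol %), 2,6-di-tert-butyl-4-methylpyridine (30 mol %), 4 Å molecular sieves, ClCH2CH2Cl, 50 °C
Reagents that add atoms: none
Why: The scandium salt should be bound in a chelate by the two carbonyl groups of the β-keto imide, so that the C13 carbonyl pulls the electrons of the cyclopropane bond C15–C16, which ionises because C15 bears two methyl groups, and the enolate oxygen then closes on the tertiary cation: the three-membered ring C1–C15–C16 becomes the five-membered ring C13–O14–C15–C1–C16 with release of the cyclopropane strain (3→5 ring expansion). The closest known reaction type is the Lewis-acid-catalysed Cloke–Wilson rearrangement of donor–acceptor cyclopropyl ketones to 2,3-dihydrofurans. The oxolene closes by intramolecular O-alkylation of the enolate inside the ion pair (five-membered closure on a trigonal cation), whereas C-recombination only returns 22. No stereocentre is created: C1 keeps all its bonds and so its R configuration, C16 becomes trigonal, and C12 is held because enolisation of a β-keto imide towards the imide-bearing carbon is blocked by allylic 1,3-strain. The step needs cleavage of C15–C16 and not of C1–C16, which the gem-dimethyl donor at C15 secures against the secondary C1, and it needs capture of the cation by oxygen rather than by the C4=C5 olefin or by loss of a proton, which the contact ion pair, the non-nucleophilic medium and the hindered pyridine base (it removes traces of triflic acid) are meant to secure.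

Step 14
Reactants: 23 methyl (1R,4Z,8R,12S)-12-{[(4R)-4-benzyl-2-oxo-1,3-oxazolidin-3-yl]carbonyl}-4,15,15-trimethyl-14-oxabicyclo[11.2.1]hexadeca-4,13(16)-diene-8-carboxylate
Product: 24 methyl (1R,4Z,8R,12S,13R)-12-{[(4R)-4-benzyl-2-oxo-1,3-oxazolidin-3-yl]carbonyl}-4,15,15-trimethyl-14-oxabicyclo[11.2.1]hexadec-4-ene-8-carboxylate
Conditions: Et3SiH (5 equiv), CF3CO2H (5 equiv), CH2Cl2, −78 to −40 °C
Reagents that add atoms: none
Why: Ionic hydrogenation: protonation of the enol ether at C16 gives the bridged oxocarbenium ion, and triethylsilane should deliver hydride to C13 from the exo face, opposite to the face spanned by the eleven-carbon bridge, setting C13 as R with C12 and C2 cis on the oxolane, at a temperature at which the C4=C5 olefin is not protonated.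

Step 15
Reactants: 24 methyl (1R,4Z,8R,12S,13R)-12-{[(4R)-4-benzyl-2-oxo-1,3-oxazolidin-3-yl]carbonyl}-4,15,15-trimethyl-14-oxabicyclo[11.2.1]hexadec-4-ene-8-carboxylate
Product: 27 (1R,4Z,8R,12S,13R)-4,15,15-trimethyl-14-oxabicyclo[11.2.1]hexadec-4-ene-8,12-dicarboxylic acid, via peroxy acid ester 25 (not isolated), via acid ester 26 (not isolated)
Conditions: LiOH, H2O2, THF/H2O, 0 °C; Na2SO3; then LiOH, THF/MeOH/H2O, rt; aq. HCl to pH 2
Reagents that add atoms: hydrogen peroxide, OO; lithium hydroxide, [Li+].[OH-]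
Why: Lithium hydroperoxide cleaves the imide at the exocyclic carbonyl without epimerising C12, sulfite reduces the peroxy acid, and hydroxide then saponifies the methyl ester, which should give the diacid with all four stereocentres and the Z olefin intact.

**Compound list**

1 | (1R,3R)-2,2-dimethyl-3-(2-methylprop-1-en-1-yl)cyclopropane-1-carboxylic acid ((+)-trans-chrysanthemic acid) | O=C(O)[C@@H]1[C@@H](C=C(C)C)C1(C)C | starting material
2 | (1R,3R)-3-(5,5-dimethyl-1,2,4-trioxolan-3-yl)-2,2-dimethylcyclopropane-1-carboxylic acid (ozonide; both epimers at the trioxolane carbon) | O=C(O)[C@@H]1[C@@H](C2OOC(C)(C)O2)C1(C)C | intermediate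
3 | (1R,3R)-3-formyl-2,2-dimethylcyclopropane-1-carboxylic acid | O=C(O)[C@@H]1[C@@H](C=O)C1(C)C | intermediate
4 | (1R,3R)-3-ethenyl-2,2-dimethylcyclopropane-1-carboxylic acid | O=C(O)[C@@H]1[C@@H](C=C)C1(C)C | intermediate
5 | 7-tert-butoxy-7-oxoheptanoic acid (mono-tert-butyl pimelate) | CC(C)(C)OC(=O)CCCCCC(=O)O | starting material
6 | (4S)-4-benzyl-1,3-oxazolidin-2-one | O=C1N[C@@H](Cc2ccccc2)CO1 | starting material
7 | 7-tert-butoxy-7-oxoheptanoic pivalic anhydride | CC(C)(C)OC(=O)CCCCCC(=O)OC(=O)C(C)(C)C | intermediate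
8 | tert-butyl 7-[(4S)-4-benzyl-2-oxo-1,3-oxazolidin-3-yl]-7-oxoheptanoate | CC(C)(C)OC(=O)CCCCCC(=O)N1[C@@H](Cc2ccccc2)COC1=O | intermediate
9 | tert-butyl (6R)-6-{[(4S)-4-benzyl-2-oxo-1,3-oxazolidin-3-yl]carbonyl}non-8-enoate | CC(C)(C)OC(=O)CCCC[C@H](CC=C)C(=O)N1[C@@H](Cc2ccccc2)COC1=O | intermediate
10 | 7-tert-butyl 1-methyl (2R)-2-(prop-2-en-1-yl)heptanedioate | CC(C)(C)OC(=O)CCCC[C@H](CC=C)C(=O)OC | intermediate
11 | 7-tert-butyl 1-methyl (2S)-2-[3-(9-borabicyclo[3.3.1]nonan-9-yl)propyl]heptanedioate | CC(C)(C)OC(=O)CCCC[C@H](CCCB1C2CCCC1CCC2)C(=O)OC | intermediate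
12 | 7-tert-butyl 1-methyl (2R)-2-(3-hydroxypropyl)heptanedioate | CC(C)(C)OC(=O)CCCC[C@H](CCCO)C(=O)OC | intermediate
13 | 7-tert-butyl 1-methyl (2R)-2-(3-oxopropyl)heptanedioate | CC(C)(C)OC(=O)CCCC[C@H](CCC=O)C(=O)OC | intermediate
14 | 7-tert-butyl 1-methyl (2R)-2-[(3Z)-4-iodopent-3-en-1-yl]heptanedioate | CC(C)(C)OC(=O)CCCC[C@H](CC/C=C(/C)I)C(=O)OC | intermediate
15 | (6R,9Z)-10-iodo-6-(methoxycarbonyl)undec-9-enoic acid | OC(=O)CCCC[C@H](CC/C=C(/C)I)C(=O)OC | intermediate
16 | (4R)-4-benzyl-1,3-oxazolidin-2-one | O=C1N[C@H](Cc2ccccc2)CO1 | starting material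
17 | (6R,9Z)-10-iodo-6-(methoxycarbonyl)undec-9-enoic pivalic anhydride | CC(C)(C)C(=O)OC(=O)CCCC[C@H](CC/C=C(/C)I)C(=O)OC | intermediate
18 | methyl (2R)-7-[(4R)-4-benzyl-2-oxo-1,3-oxazolidin-3-yl]-2-[(3Z)-4-iodopent-3-en-1-yl]-7-oxoheptanoate | O=C(CCCC[C@H](CC/C=C(/C)I)C(=O)OC)N1[C@H](Cc2ccccc2)COC1=O | intermediate
19 | (1R,3R)-3-ethenyl-2,2-dimethylcyclopropane-1-carbonyl chloride | O=C(Cl)[C@@H]1[C@@H](C=C)C1(C)C | intermediate
20 | methyl (2R,6S)-7-[(4R)-4-benzyl-2-oxo-1,3-oxazolidin-3-yl]-6-{[(1R,3R)-3-ethenyl-2,2-dimethylcyclopropyl]carbonyl}-2-[(3Z)-4-iodopent-3-en-1-yl]-7-oxoheptanoate | O=C([C@@H]1[C@@H](C=C)C1(C)C)[C@H](CCC[C@H](CC/C=C(/C)I)C(=O)OC)C(=O)N1[C@H](Cc2ccccc2)COC1=O | intermediate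
21 | methyl (2R,6S)-7-[(4R)-4-benzyl-2-oxo-1,3-oxazolidin-3-yl]-6-({(1R,3R)-3-[2-(9-borabicyclo[3.3.1]nonan-9-yl)ethyl]-2,2-dimethylcyclopropyl}carbonyl)-2-[(3Z)-4-iodopent-3-en-1-yl]-7-oxoheptanoate | O=C([C@@H]1[C@@H](CCB2C3CCCC2CCC3)C1(C)C)[C@H](CCC[C@H](CC/C=C(/C)I)C(=O)OC)C(=O)N1[C@H](Cc2ccccc2)COC1=O | intermediate
22 | methyl (1R,3S,7R,10Z,14R)-3-{[(4R)-4-benzyl-2-oxo-1,3-oxazolidin-3-yl]carbonyl}-11,15,15-trimethyl-2-oxobicyclo[12.1.0]pentadec-10-ene-7-carboxylate | C/C1=C/CC[C@H](C(=O)OC)CCC[C@H](C(=O)N2[C@H](Cc3ccccc3)COC2=O)C(=O)[C@@H]2[C@@H](CC1)C2(C)C | intermediate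
23 | methyl (1R,4Z,8R,12S)-12-{[(4R)-4-benzyl-2-oxo-1,3-oxazolidin-3-yl]carbonyl}-4,15,15-trimethyl-14-oxabicyclo[11.2.1]hexadeca-4,13(16)-diene-8-carboxylate | C/C1=C/CC[C@H](C(=O)OC)CCC[C@H](C(=O)N2[C@H](Cc3ccccc3)COC2=O)C2=C[C@@H](CC1)C(C)(C)O2 | intermediate
24 | methyl (1R,4Z,8R,12S,13R)-12-{[(4R)-4-benzyl-2-oxo-1,3-oxazolidin-3-yl]carbonyl}-4,15,15-trimethyl-14-oxabicyclo[11.2.1]hexadec-4-ene-8-carboxylate | C/C1=C/CC[C@H](C(=O)OC)CCC[C@H](C(=O)N2[C@H](Cc3ccccc3)COC2=O)[C@H]2C[C@@H](CC1)C(C)(C)O2 | intermediate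
25 | (1R,4Z,8R,12S,13R)-8-(methoxycarbonyl)-4,15,15-trimethyl-14-oxabicyclo[11.2.1]hexadec-4-ene-12-carboperoxoic acid | C/C1=C/CC[C@H](C(=O)OC)CCC[C@H](C(=O)OO)[C@H]2C[C@@H](CC1)C(C)(C)O2 | intermediate
26 | (1R,4Z,8R,12S,13R)-8-(methoxycarbonyl)-4,15,15-trimethyl-14-oxabicyclo[11.2.1]hexadec-4-ene-12-carboxylic acid | C/C1=C/CC[C@H](C(=O)OC)CCC[C@H](C(=O)O)[C@H]2C[C@@H](CC1)C(C)(C)O2 | intermediate
27 | (1R,4Z,8R,12S,13R)-4,15,15-trimethyl-14-oxabicyclo[11.2.1]hexadec-4-ene-8,12-dicarboxylic acid (CNP0115244.2) | C/C1=C/CC[C@H](C(=O)O)CCC[C@H](C(=O)O)[C@H]2C[C@@H](CC1)C(C)(C)O2 | target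

**Step count and risks**

Total step count: 15 (steps 1–2 for the cyclopropane acid, steps 3–10 for the chain imide, steps 11–15 after their union).
Longest linear sequence: 13 steps (steps 3–15, from 5).

Steps most likely to fail:

1. Step 13 (key step). The bond C15–C16 may ionise sluggishly because the donor is purely alkyl; the tertiary cation may lose a proton or be captured across the ring by the C4=C5 olefin; traces of acid may isomerise that olefin. The fallback sets out from 22 and comes back at 23. Heating 22 (o-dichlorobenzene, 180 °C) should open the same C15–C16 bond without a cation, by the thermal homo-1,5-hydrogen shift (enolene rearrangement) of a methyl hydrogen cis to the acyl group, to give the isopropenyl ketone F1. Acid-catalysed Markovnikov cycloisomerisation of this γ,δ-unsaturated ketone (pyridinium p-toluenesulfonate, benzene, 60 °C), a known route to 4,5-dihydrofurans, should then close the oxolene and give 23.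

2. Step 12. The aqueous carbonate of the coupling may epimerise C12 or cleave the β-keto imide by retro-Claisen reaction, 9-BBN may reduce the ketone, and oligomers may form instead of the ring. The fallback sets out from 20 and comes back at 22; it masks the ketone at the alcohol oxidation level during the coupling. Chelation-controlled reduction with Zn(BH4)2 (CH2Cl2, −20 °C) should give the syn β-hydroxy imide F2. Silylation (Et3SiOSO2CF3, 2,6-lutidine) gives the triethylsilyl ether F3. Hydroboration with 9-BBN gives the alkylborane F4, and the same Suzuki–Miyaura macrocyclisation gives the macrocyclic silyl ether F5. Desilylation (HF·pyridine) gives the macrocyclic alcohol F6, and Dess–Martin oxidation returns 22. The configuration of the temporary carbinol centre does not matter, since it is oxidised again.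

3. Step 14. The oxocarbenium ion may lose the C12 proton reversibly (loss of the C12 configuration through the exocyclic enol ether), hydride may arrive on the wrong face, or the C4=C5 olefin may attack the cation across the ring. The fallback sets out from 23 and comes back at 24. Addition of methanol to the enol ether (pyridinium p-toluenesulfonate, MeOH, 0 °C) should give the methyl ketal F7. Lewis-acid ketal reduction (Et3SiH, BF3·OEt2, CH2Cl2/MeCN, −78 °C) then forms the oxocarbenium ion under aprotic conditions in the presence of excess hydride, which shortens its lifetime, and should give 24.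

Further compounds
F1 | step 13 | methyl (1R,4Z,8R,11S)-11-{[(4R)-4-benzyl-2-oxo-1,3-oxazolidin-3-yl]carbonyl}-5-methyl-10-oxo-8-(prop-1-en-2-yl)cyclotetradec-4-ene-1-carboxylate | C/C1=C/CC[C@H](C(=O)OC)CCC[C@H](C(=O)N2[C@H](Cc3ccccc3)COC2=O)C(=O)C[C@@H](CC1)C(C)=C
F2 | step 12 | methyl (2R,6S)-7-[(4R)-4-benzyl-2-oxo-1,3-oxazolidin-3-yl]-6-{(R)-[(1R,3R)-3-ethenyl-2,2-dimethylcyclopropyl](hydroxy)methyl}-2-[(3Z)-4-iodopent-3-en-1-yl]-7-oxoheptanoate | O[C@H]([C@@H]1[C@@H](C=C)C1(C)C)[C@H](CCC[C@H](CC/C=C(/C)I)C(=O)OC)C(=O)N1[C@H](Cc2ccccc2)COC1=O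
F3 | step 12 | methyl (2R,6S)-7-[(4R)-4-benzyl-2-oxo-1,3-oxazolidin-3-yl]-6-{(R)-[(1R,3R)-3-ethenyl-2,2-dimethylcyclopropyl][(triethylsilyl)oxy]methyl}-2-[(3Z)-4-iodopent-3-en-1-yl]-7-oxoheptanoate | CC[Si](CC)(CC)O[C@H]([C@@H]1[C@@H](C=C)C1(C)C)[C@H](CCC[C@H](CC/C=C(/C)I)C(=O)OC)C(=O)N1[C@H](Cc2ccccc2)COC1=O
F4 | step 12 | B-alkyl-9-borabicyclo[3.3.1]nonane adduct of F3 (boron on the terminal carbon of the former vinyl group) | CC[Si](CC)(CC)O[C@H]([C@@H]1[C@@H](CCB2C3CCCC2CCC3)C1(C)C)[C@H](CCC[C@H](CC/C=C(/C)I)C(=O)OC)C(=O)N1[C@H](Cc2ccccc2)COC1=O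
F5 | step 12 | methyl (1R,2R,3S,7R,10Z,14R)-3-{[(4R)-4-benzyl-2-oxo-1,3-oxazolidin-3-yl]carbonyl}-11,15,15-trimethyl-2-[(triethylsilyl)oxy]bicyclo[12.1.0]pentadec-10-ene-7-carboxylate | C/C1=C/CC[C@H](C(=O)OC)CCC[C@H](C(=O)N2[C@H](Cc3ccccc3)COC2=O)[C@H](O[Si](CC)(CC)CC)[C@@H]2[C@@H](CC1)C2(C)C
F6 | step 12 | methyl (1R,2R,3S,7R,10Z,14R)-3-{[(4R)-4-benzyl-2-oxo-1,3-oxazolidin-3-yl]carbonyl}-2-hydroxy-11,15,15-trimethylbicyclo[12.1.0]pentadec-10-ene-7-carboxylate | C/C1=C/CC[C@H](C(=O)OC)CCC[C@H](C(=O)N2[C@H](Cc3ccccc3)COC2=O)[C@H](O)[C@@H]2[C@@H](CC1)C2(C)C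
F7 | step 14 | methyl (1R,4Z,8R,12S)-12-{[(4R)-4-benzyl-2-oxo-1,3-oxazolidin-3-yl]carbonyl}-13-methoxy-4,15,15-trimethyl-14-oxabicyclo[11.2.1]hexadec-4-ene-8-carboxylate (both epimers at C13) | C/C1=C/CC[C@H](C(=O)OC)CCC[C@H](C(=O)N2[C@H](Cc3ccccc3)COC2=O)C2(OC)C[C@@H](CC1)C(C)(C)O2
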